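Counted in monomer units per chain begun, maple and larch share one target, so a quick number starts there.

| flask | free monomer | transfer agent | protic impurity | pre-initiator | remark | time |
|---|---|---|---|---|---|---|
| Wednesday's | 1.1 M | 0.011 M | 0.022 M | 38 mM | run made earlier |  |
| maple | 1.1 M | 0.0110 M | 0.0220 M | 19 mM |  | 15 min |
| larch | 1.1 M | 0.0110 M | 0.0220 M | 19 mM |  | 8.0 min |

Wednesday's run (percent of the free monomer charged)

| time / s | monomer in chains / % | free monomer / % |
|---|---|---|
| 10.0 | 0.2 | 97.7 |
| 12.0 | 0.4 | 98.2 |
| 15.0 | 0 | 97.2 |
| 25.0 | 0.8 | 97.0 |
| 40.0 | 0.7 | 96.6 |
| 60.0 | 1.2 | 96.2 |
| 90.0 | 5.2 | 92.8 |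

(readings scatter by 0.5 percentage points)

- the average divides the monomer in chains by the number of chains begun, living and dead together
- the earlier runs do not show the number of chains; that part of a forecast is a guess
- no earlier run changes the charge of pre-initiator; that part of a forecast is a guess

* which of the two ends with the longer chains by the average number of monomer units in a chain (chains begun, living or dead) ("neither" if they lie within 10%) (maple / larch / neither)
* average number of monomer units in a chain (chains begun, living or dead) at the end, maple
* average number of monomer units in a chain (chains begun, living or dead) at the end, larch

At the last reading of Wednesday's run, 90.0 s, free monomer and monomer in chains leave a gap of 2.00%. The protic impurity charge is 2.00% of the free monomer charge, so we take it that the impurity removes its own amount of monomer. If each pre-initiator then begins one chain, the rest is shared out: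

(free monomer − protic impurity) / pre-initiator = (1.1 M − 0.0220 M) / 19 mM = 56.7

This is the full-charge length, the monomer available per pre-initiator charged, or target degree of polymerisation. Taking one chain per pre-initiator charged, we estimate the length as the conversion times this figure.

For the conversion we suppose that chains appear at a steady rate. Monomer in chains then grows with the square of time, and we guess that it scales with the charge. From Wednesday's 5.2%, the first pass gives:

maple: 260%; larch: 74.0%

Maple's figure exceeds the whole charge, so we put it back in, letting consumed monomer thin what remains, with conversion = 1 − exp(−first pass):

maple: 92.6%; larch: 52.3%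

estimated length: maple about 52.5; larch about 29.7

We commit to maple. The forecast, your hunch, differs: neither, with 1 (0.4 to 45) for maple and 1 (0.4 to 40) for larch, on the ground that “nearly every chain should die early”.

The flask gives maple: 52.7 monomer units per chain in maple and 41.0 in larch.

    free monomer + initiator → living end + monomer in chains (k = 0.0880 M⁻¹ s⁻¹)
    free monomer + living end → monomer in chains + living end, rate k2*[living end]*[free monomer] (k = 0.220 M⁻¹ s⁻¹)
    living end + transfer agent → dead chain (kL = 0.130 M⁻¹ s⁻¹)
    protic impurity + free monomer → quenched substrate (k = 1.50 M⁻¹ s⁻¹)
    pre-initiator → initiator (k = 0.00190 s⁻¹)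

At 15.0 min maple holds 73.3% of its monomer in chains, and 18.1% of its pre-initiator remains. Against the full-charge length, maple stands at 92.9% and larch at 72.3%. Left ten times as long, maple reaches 57.6 at 150 min and larch 57.6 at 80.0 min, beside the full-charge 56.7, with initiator in larch standing at 3.00 × 10⁻⁴ M.

The readings were generated by integration on assumed constants, noise included.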